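**Retrosynthetic overview**

1. The target is a flavonol in which the C3 hydroxyl oxygen (O3) lies between C2, which carries ring B, and the C4 carbonyl, which is attached to ring A. O3 is used as a one-atom ester tether, so ring C is cut at C3–C4 and O1–C2, leading back to a phenacyl ester of a protected salicylic acid.
2. Forward, an O-to-C 1,2-acyl shift across O3 joins C3 to C4, and acid then closes O1–C2. Pyranone ring C is the only ring formed (rings A and B are bought), and the 3-OH arrives free without an oxidation step.
3. The phenacyl ester is cut at the O3–CH2 bond into a ring B α-bromoketone and a ring A benzoic acid.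
4. The bromoketone comes from 3,4-dihydroxyacetophenone (4-O-MOM, 3-O-prenyl, bromination through the silyl enol ether). The acid comes from 2,4,5-trihydroxybenzaldehyde (tris-MOM ether, chlorite oxidation).
5. The salicylate oxygen is carried as a MOM ether, not as a free phenol, so that the ester carbonyl stays electrophilic and the aldehyde oxidation is clean. The acid that closes ring C also removes every MOM group.

Key step: step 7

Remark on the chemistry (assumption): in methanolic HCl at or below 40 °C the aryl MOM acetals are taken to solvolyse faster than the aryl prenyl ether ionises. Ring closure and removal of all MOM groups are therefore run in one flask, and the MOM-protected flavonol is passed through without isolation.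

**Route**

Step 1
Reactants: 1 1-(3,4-dihydroxyphenyl)ethanone
Product: 2 1-[3-hydroxy-4-(methoxymethoxy)phenyl]ethanone
Conditions: MOMCl (1.05 equiv), K2CO3 (1.1 equiv), acetone, 0 °C → rt
Reagents that add atoms: chloromethyl methyl ether (MOMCl), COCCl
Why: The 4-OH is para to the acetyl group and is the more acidic catechol hydroxyl, so the mono-phenoxide formed with one equivalent of carbonate should be alkylated there by the reactive chloromethyl ether (regioselective Williamson-type O-alkylation).

Step 2
Reactants: 2 1-[3-hydroxy-4-(methoxymethoxy)phenyl]ethanone; 3 prenyl bromide (1-bromo-3-methylbut-2-ene)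
Product: 4 1-[4-(methoxymethoxy)-3-(3-methylbut-2-enyloxy)phenyl]ethanone
Conditions: K2CO3, DMF, rt
Reagents that add atoms: none
Why: Williamson ether synthesis, in which the remaining phenoxide displaces the primary allylic bromide by SN2 while the MOM acetal and the ketone are inert to carbonate.

Step 3
Reactants: 4 1-[4-(methoxymethoxy)-3-(3-methylbut-2-enyloxy)phenyl]ethanone
Product: 6 2-bromo-1-[4-(methoxymethoxy)-3-(3-methylbut-2-enyloxy)phenyl]ethanone, via trimethylsilyl enol ether 5 (not isolated)
Conditions: LiN(SiMe3)2 (1.05 equiv), Me3SiCl, THF, −78 °C; then NBS (1.0 equiv), THF, −78 → 0 °C, dark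
Reagents that add atoms: N-bromosuccinimide, O=C1CCC(=O)N1Br
Why: Enolate silylation followed by bromination of the silyl enol ether with NBS should be site-specific, because the enol ether is far more nucleophilic than the trisubstituted prenyl olefin or the arene and no HBr is released, so the olefin and the MOM acetal survive.

Step 4
Reactants: 7 2,4,5-trihydroxybenzaldehyde
Product: 8 2,4,5-tris(methoxymethoxy)benzaldehyde
Conditions: MOMCl (4.5 equiv), i-Pr2NEt (6 equiv), CH2Cl2, 0 → 40 °C, Ar
Reagents that add atoms: chloromethyl methyl ether (MOMCl), COCCl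
Why: Exhaustive O-alkylation of the phenols with MOMCl and a hindered amine, where the excess reagent and warming should also cap the hydrogen-bonded 2-OH and argon protects the air-sensitive triol.

Step 5
Reactants: 8 2,4,5-tris(methoxymethoxy)benzaldehyde
Product: 9 2,4,5-tris(methoxymethoxy)benzoic acid
Conditions: NaClO2, NaH2PO4, 2-methyl-2-butene, t-BuOH–H2O, 0 °C → rt; work-up at pH 4–5
Reagents that add atoms: NaClO2 (sodium chlorite), [Na+].[O-]Cl=O
Why: Pinnick oxidation, in which chlorous acid oxidises the aldehyde, 2-methyl-2-butene traps the hypochlorous acid so the electron-rich ring is not chlorinated, and the phosphate buffer leaves the MOM acetals intact.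

Step 6
Reactants: 9 2,4,5-tris(methoxymethoxy)benzoic acid; 6 2-bromo-1-[4-(methoxymethoxy)-3-(3-methylbut-2-enyloxy)phenyl]ethanone
Product: 10 2-[4-(methoxymethoxy)-3-(3-methylbut-2-enyloxy)phenyl]-2-oxoethyl 2,4,5-tris(methoxymethoxy)benzoate
Conditions: KHCO3 (1.5 equiv), DMF, rt
Reagents that add atoms: none
Why: Phenacyl ester formation by SN2 attack of the carboxylate on the α-bromoketone, with a base too weak to enolise the product or start acyl transfer.

Step 7
Reactants: 10 2-[4-(methoxymethoxy)-3-(3-methylbut-2-enyloxy)phenyl]-2-oxoethyl 2,4,5-tris(methoxymethoxy)benzoate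
Product: 13 3,6,7-trihydroxy-2-[4-hydroxy-3-(3-methylbut-2-enyloxy)phenyl]-4H-chromen-4-one, via 2-hydroxy-1,3-diketone 11 (not isolated), via tris-MOM flavonol 12 (not isolated)
Conditions: LiN(SiMe3)2 (2.5 equiv), THF, −78 → 0 °C, Ar; then HCl, MeOH, 0 → 40 °C
Reagents that add atoms: none
Why: Proposed new method: LiN(SiMe3)2 forms the lithium enolate of the aryl ketone, whose α-carbon attacks the ester carbonyl held one atom away by O3 and passes through a lithium alkoxy-oxirane that collapses by breaking the acyl–O3 bond, so the ring A acyl carbon (C4) becomes bonded to C3 and the tether oxygen is left as the C3 alkoxide; a second equivalent of base removes the doubly activated C3–H and stores diketone 11 as its enediolate, which pulls the shift forward and blocks retro-Claisen cleavage and back-migration. The closest known reaction type is the base-induced 1,2 O-to-C acyl migration of α-acyloxy ketones to α-hydroxy-1,3-diketones (the O-tethered counterpart of the Baker–Venkataraman rearrangement), joined here to the acid cyclodehydration of an o-hydroxyaryl 1,3-diketone used in flavone synthesis. In methanolic HCl the MOM ether ortho to the new ketone should be lost first, the freed phenol oxygen (O1) adds to the ring B ketone carbon (C2) in a 6-exo-trig closure, and the hemiketal loses water by β-elimination to give pyranone ring C (12), after which the three remaining MOM ethers are solvolysed to 13. No stereocenter is formed. The step needs C-acylation to beat intermolecular Claisen reaction and ester cleavage, and needs the prenyl ether to outlast the acetals: the short O3 tether and the non-nucleophilic amide base secure the first, the MOM cap on the 2-oxygen keeps the ester electrophilic by avoiding a deactivating phenoxide, and the faster acetal solvolysis at or below 40 °C under argon should secure the second.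

**Compound list**

1 | 1-(3,4-dihydroxyphenyl)ethanone | CC(=O)c1ccc(O)c(O)c1 | starting material
2 | 1-[3-hydroxy-4-(methoxymethoxy)phenyl]ethanone | CC(=O)c1ccc(OCOC)c(O)c1 | intermediate
3 | prenyl bromide (1-bromo-3-methylbut-2-ene) | CC(C)=CCBr | starting material
4 | 1-[4-(methoxymethoxy)-3-(3-methylbut-2-enyloxy)phenyl]ethanone | CC(=O)c1ccc(OCOC)c(OCC=C(C)C)c1 | intermediate
5 | trimethyl({1-[4-(methoxymethoxy)-3-(3-methylbut-2-enyloxy)phenyl]ethenyl}oxy)silane (silyl enol ether, not isolated) | C=C(O[Si](C)(C)C)c1ccc(OCOC)c(OCC=C(C)C)c1 | intermediate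
6 | 2-bromo-1-[4-(methoxymethoxy)-3-(3-methylbut-2-enyloxy)phenyl]ethanone | BrCC(=O)c1ccc(OCOC)c(OCC=C(C)C)c1 | intermediate
7 | 2,4,5-trihydroxybenzaldehyde | O=Cc1cc(O)c(O)cc1O | starting material
8 | 2,4,5-tris(methoxymethoxy)benzaldehyde | O=Cc1cc(OCOC)c(OCOC)cc1OCOC | intermediate
9 | 2,4,5-tris(methoxymethoxy)benzoic acid | OC(=O)c1cc(OCOC)c(OCOC)cc1OCOC | intermediate
10 | 2-[4-(methoxymethoxy)-3-(3-methylbut-2-enyloxy)phenyl]-2-oxoethyl 2,4,5-tris(methoxymethoxy)benzoate | CC(C)=CCOc1cc(C(=O)COC(=O)c2cc(OCOC)c(OCOC)cc2OCOC)ccc1OCOC | intermediate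
11 | 2-hydroxy-1-[4-(methoxymethoxy)-3-(3-methylbut-2-enyloxy)phenyl]-3-[2,4,5-tris(methoxymethoxy)phenyl]propane-1,3-dione (formed as its dilithium enediolate, not isolated) | CC(C)=CCOc1cc(C(=O)C(O)C(=O)c2cc(OCOC)c(OCOC)cc2OCOC)ccc1OCOC | intermediate
12 | 3-hydroxy-6,7-bis(methoxymethoxy)-2-[4-(methoxymethoxy)-3-(3-methylbut-2-enyloxy)phenyl]-4H-chromen-4-one (not isolated) | CC(C)=CCOc1cc(-c2oc3cc(OCOC)c(OCOC)cc3c(=O)c2O)ccc1OCOC | intermediate
13 | 3,6,7-trihydroxy-2-[4-hydroxy-3-(3-methylbut-2-enyloxy)phenyl]-4H-chromen-4-one (CNP0086069.0) | CC(C)=CCOc1cc(-c2oc3cc(O)c(O)cc3c(=O)c2O)ccc1O | target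

**Step count**

Total: 7 steps. Longest linear sequence: 5 steps (steps 1, 2, 3, 6, 7). The ring A branch (steps 4 and 5) joins at step 6.

**Steps most likely to fail**

1. Step 7 (proposed new method). The enolate may react between molecules (Claisen or aldol oligomerisation) or pass the acyl group between the two enediol oxygens instead of onto carbon. The hydroxy-diketone may undergo retro-Claisen cleavage or back-migration before closure. In the acid stage, ionisation of the prenyl ether may compete with acetal solvolysis.
Fallback (known chemistry; sets out from 6 and 9, returns at 13): an intermolecular crossed Claisen acylation with O3 protected, which is the diketone route to flavonols with an α-alkoxy ketone. Bromoketone 6 with KOAc in DMF should give 2-[4-(methoxymethoxy)-3-(3-methylbut-2-enyloxy)phenyl]-2-oxoethyl acetate F1. K2CO3 in MeOH at 0 °C should free 2-hydroxy-1-[4-(methoxymethoxy)-3-(3-methylbut-2-enyloxy)phenyl]ethanone F2, which MOMCl and i-Pr2NEt in CH2Cl2 should cap as 2-(methoxymethoxy)-1-[4-(methoxymethoxy)-3-(3-methylbut-2-enyloxy)phenyl]ethanone F3. Acid 9 with 1,1'-carbonyldiimidazole in THF should give the acyl imidazole 1H-imidazol-1-yl[2,4,5-tris(methoxymethoxy)phenyl]methanone F4. The lithium enolate of F3 (LiN(SiMe3)2, 2.2 equiv, THF, −78 °C) acylated by F4 should give 2-(methoxymethoxy)-1-[4-(methoxymethoxy)-3-(3-methylbut-2-enyloxy)phenyl]-3-[2,4,5-tris(methoxymethoxy)phenyl]propane-1,3-dione F5. HCl in MeOH at 40 °C should then remove the five MOM groups and cyclodehydrate F5 to 13.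

2. Step 3. Electrophilic bromine may add to or allylically brominate the prenyl double bond, or brominate the alkoxy-substituted ring. The silyl enol ether may also be desilylated back to 4 before bromination.
Fallback (sets out from 4, returns at 10, bypassing 6): the ester is assembled by carbenoid O–H insertion with no electrophilic halogen. The lithium enolate of 4 (LiN(SiMe3)2, THF, −78 °C) acylated with 2,2,2-trifluoroethyl trifluoroacetate should give 4,4,4-trifluoro-1-[4-(methoxymethoxy)-3-(3-methylbut-2-enyloxy)phenyl]butane-1,3-dione F6. With methanesulfonyl azide, Et3N and one equivalent of water in MeCN, F6 should undergo detrifluoroacetylative diazo transfer to 2-diazo-1-[4-(methoxymethoxy)-3-(3-methylbut-2-enyloxy)phenyl]ethanone F7. F7 and acid 9 with Rh2(OAc)4 (1 mol %) in CH2Cl2 at rt should give ester 10.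

3. Step 1. Alkylation may run on to the bis-MOM ether or occur partly at the 3-OH, giving a mixture of regioisomers that is hard to separate.
Fallback (sets out from 1, returns at 4, bypassing 2): the order of the two alkylations is inverted through the catecholate dianion. Ketone 1 with NaH (2.1 equiv) in DMSO gives the dianion, whose more basic 3-oxygen should be alkylated by one equivalent of 3 to give 1-[4-hydroxy-3-(3-methylbut-2-enyloxy)phenyl]ethanone F8. MOMCl and i-Pr2NEt in CH2Cl2 should then cap the 4-OH to give 4.

**Further compounds**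

F1 | step 7 | 2-[4-(methoxymethoxy)-3-(3-methylbut-2-enyloxy)phenyl]-2-oxoethyl acetate | CC(=O)OCC(=O)c1ccc(OCOC)c(OCC=C(C)C)c1
F2 | step 7 | 2-hydroxy-1-[4-(methoxymethoxy)-3-(3-methylbut-2-enyloxy)phenyl]ethanone | OCC(=O)c1ccc(OCOC)c(OCC=C(C)C)c1
F3 | step 7 | 2-(methoxymethoxy)-1-[4-(methoxymethoxy)-3-(3-methylbut-2-enyloxy)phenyl]ethanone | COCOCC(=O)c1ccc(OCOC)c(OCC=C(C)C)c1
F4 | step 7 | 1H-imidazol-1-yl[2,4,5-tris(methoxymethoxy)phenyl]methanone | O=C(c1cc(OCOC)c(OCOC)cc1OCOC)n1ccnc1
F5 | step 7 | 2-(methoxymethoxy)-1-[4-(methoxymethoxy)-3-(3-methylbut-2-enyloxy)phenyl]-3-[2,4,5-tris(methoxymethoxy)phenyl]propane-1,3-dione | CC(C)=CCOc1cc(C(=O)C(OCOC)C(=O)c2cc(OCOC)c(OCOC)cc2OCOC)ccc1OCOC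
F6 | step 3 | 4,4,4-trifluoro-1-[4-(methoxymethoxy)-3-(3-methylbut-2-enyloxy)phenyl]butane-1,3-dione | CC(C)=CCOc1cc(C(=O)CC(=O)C(F)(F)F)ccc1OCOC
F7 | step 3 | 2-diazo-1-[4-(methoxymethoxy)-3-(3-methylbut-2-enyloxy)phenyl]ethanone | CC(C)=CCOc1cc(C(=O)C=[N+]=[N-])ccc1OCOC
F8 | step 1 | 1-[4-hydroxy-3-(3-methylbut-2-enyloxy)phenyl]ethanone | CC(=O)c1ccc(O)c(OCC=C(C)C)c1
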